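If a flask loses free monomer in proportion to the amount present, the logarithm of charged over free rises in a straight line with time, and its slope k is a pseudo-first-order constant. Saturday's run can test this.

all flasks: initiator 0.89 mM; impurity 0.19 mM
- Saturday's: free monomer 0.48 M; run made earlier
- flask: free monomer 0.24 M; time 5.0 d

Saturday's run (percent of the free monomer charged)

| time / h | monomer in chains / % | free monomer / % |
|---|---|---|
| 5.00 | 13 | 85 |
| 12.0 | 32 | 67 |
| 25.0 | 61 | 44 |
| 40.0 | 77 | 23 |

(readings scatter by 1.5 percentage points)

- the average divides the monomer in chains by the number of chains begun, living and dead together
- the analysis behind the earlier runs scatters by 1.5 percentage points, standard deviation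
- the earlier runs do not show the number of chains; that part of a forecast is a guess

- average number of monomer units in a chain (chains begun, living or dead) at 5.0 d
- part of the free monomer that has reacted at 5.0 d

Read row by row, Saturday's free monomer gives a slope of 0.0325 h⁻¹ in the first row and 0.0328 h⁻¹ in the third. The last row, with the longest time, gives k, the slope of that logarithm, as 0.0367 h⁻¹. This reading is higher than the first row's slope, so these three rows show no fall in the slope up to 40.0 h.

The flask has the same initiator and impurity as Saturday's run, but half the free monomer. Taking k, a rate per unit of free monomer, as the same in this flask, the reckoning here runs it out to 3.00 times the last row's time and gets 98.8% reacted. The rows do not show the number of chains, so this reckoning gives no average.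

The forecast gives 98% reacted and 285 units per chain, and says of the count: “Chains begun are a guess”.

The flask gives 98.5% reacted and 2380 units per chain, 8.35 times the forecast's average.

    free monomer + initiator → living end + monomer in chains (k = 0.330 M⁻¹ h⁻¹)
    free monomer + living end → monomer in chains + living end, rate k2*[living end]*[free monomer] (k = 360 M⁻¹ h⁻¹)
    initiator + impurity → spent initiator A (k = 13000 M⁻¹ h⁻¹)
    free monomer + initiator → spent initiator B (k = 1.80 M⁻¹ h⁻¹)
    2 initiator → spent initiator C (k = 67.0 M⁻¹ h⁻¹)

Divided by the chain-step constant k2, k as read from Saturday's run stands for 1.02 × 10⁻⁴ M of living end; the scheme makes one living end per chain begun, and this flask's monomer in chains over that amount gives 2310 units. The neighbour charged with 7.6 × 10⁻⁴ M of impurity holds 2.19 × 10⁻⁵ M of living end at 5.00 d, against 9.92 × 10⁻⁵ M in this flask. With that amount taken as standing throughout, k scales to 0.00810 h⁻¹, and over 5.0 d that reckons 62.2% reacted. That neighbour gives 60.9% reacted and 6680 units per chain.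

(The runs are simulated with made-up constants; scatter was added.)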